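Late in Friday's run, from 76 min to 120 min, [starting material] falls from 163.0 mM to 116.0 mM, a rate of 1.07 mM min⁻¹, and that stretch passes through the 150 mM charged to Sunday's flask. Divide the mean amount there by that rate and you get 131 min. Carry this clock, the amount present over the rate at which it goes, the reciprocal of a pseudo-first-order constant.

| flask | starting material | free catalyst | time |
|---|---|---|---|
| Friday's | 300 mM | 30.0 mM |  |
| Thursday's | 300 mM | 90.0 mM |  |
| Sunday's | 150 mM | 9.90 mM | 120 min |

| run | time / min | [starting material] / mM |
|---|---|---|
| Friday's run | 4.8 | 290.6 |
| Friday's run | 7.6 | 282.5 |
| Friday's run | 12 | 272.4 |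
| Friday's run | 19 | 257.5 |
| Friday's run | 30 | 238.7 |
| Friday's run | 48 | 205.2 |
| Friday's run | 76 | 163.0 |
| Friday's run | 120 | 116.0 |
| Thursday's run | 4.8 | 178.8 |
| Thursday's run | 7.6 | 110.2 |
| Thursday's run | 12 | 40.2 |
| Thursday's run | 19 | 5.0 |
| Thursday's run | 30 | 0 |
| Thursday's run | 48 | 0 |
| Thursday's run | 76 | 1.3 |
| Thursday's run | 120 | 0.6 |

(each reading ± 0.9 mM)

- Overall: starting material -> target, with free catalyst as catalyst.
- Constant volume, constant temperature.
- Bound and free are read together.
- An order is taken over about fifteen percent of the charge, up and down.

- the exponent of [free catalyst] in the starting rate at the charge of the Friday's run (at the point where two percent of the starting material have become target)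
- starting material in the Sunday's run at 120 min, as a share of the starting material charged

Now turn the question round. For Sunday's flask to lose half its charge by 120 min, its clock must be 173 min, yet it holds a third of the free catalyst of Friday's flask. Starting from Friday's late clock, you can allow an order in [free catalyst] of 0.254 and no higher.

So read the order. At the same charge of starting material, the first readings give a clock of 153 min for Friday's flask and 11.9 min for Thursday's. That makes the order 2.33, a chord between two catalyst levels, far above what a half loss allows. Friday's first drop, 9.40 mM, carries a scatter of 0.9 mM.

My reckoning stretches Sunday's clock to 1720 min, ten times the 173 min asked for above, so 93.3% of the starting material stays.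

The forecast, which by its own account rests on two catalyst levels “this rests on two catalyst levels only”, says 3 (from 2.2 to 3.9) and 97% (from 90% to 99.5%).

The flask gives an order of 2.2 and 84.2% of the starting material left, by these steps:

    free catalyst + starting material ⇌ catalyst-substrate complex, settled at all times (0.5010 L mol⁻¹)
    catalyst-substrate complex + free catalyst → target + 2 free catalyst (88.20 L mol⁻¹ min⁻¹)
    free catalyst + starting material → spent catalyst + starting material (0.04590 L mol⁻¹ min⁻¹)
    catalyst-substrate complex + starting material ⇌ doubly bound catalyst, settled at all times (29.10 L mol⁻¹)

Sunday's flask loses 23.7 mM over 120 min, so its clock, the charge over the mean rate, is 760 min, shorter than my 1720 min. In Friday's flask, the rate of product formation of 2.2 mM min⁻¹, where two percent of the starting material have turned, gives a clock of 136 min. Multiplied by the natural logarithm of two, that clock is 94.3 min, and the time for half the charge to become target in Friday's flask is 86.2 min.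

(The numbers in the tables stem from a simulated flask from invented constants; noise was put on by code.)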